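Assumption: kukoamine B has no stereocentre and is achiral, so the "single enantiomer" is simply the compound drawn and no stereocontrol is needed.

## Retrosynthetic overview

1. Target ⇐ one global hydrogenation of a precursor in which the four phenols are benzyl ethers, the central secondary amine is N-benzylated and the terminal primary amine is an azide.
2. Central amine–butyl bond ⇐ SN2 of the right-hand secondary amine BnNH(CH2)3NHC(O)R on the 4-chlorobutyl arm of the left-hand tertiary amide N3(CH2)3N(C(O)R)(CH2)4Cl (R = 2-[3,4-bis(benzyloxy)phenyl]ethyl).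
3. Left-hand half ⇐ new three-component opening of a 2-substituted 5,6-dihydro-4H-1,3-oxazine: N-alkylation by 4-chlorobutyl triflate, then azide at the O–CH2 carbon. This forms the amide N–butyl bond, unveils the tertiary amide and forms the C–N bond of the future primary amine.
4. Both acyl groups ⇐ one tribenzylated dihydrocaffeic ester, by aminolysis with 3-aminopropan-1-ol or with N-benzylpropane-1,3-diamine.
5. Rings: the target is acyclic; the only ring made is the dihydrooxazine (Mitsunobu cyclodehydration), formed once and opened in the key step.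

## Route

Step 1
Reactants: 1 3-(3,4-dihydroxyphenyl)propanoic acid
Product: 2 benzyl 3-[3,4-bis(benzyloxy)phenyl]propanoate
Conditions: BnBr (3.5 equiv), K2CO3 (4 equiv), DMF, 60 °C, N2
Reagents that add atoms: benzyl bromide BrCc1ccccc1
Why: Williamson O-alkylation of both phenoxides and SN2 esterification of the carboxylate proceed together under carbonate base, giving one fully benzylated, hydrogenolysis-labile building block that serves for both acyl groups.

Step 2
Reactants: 2 benzyl 3-[3,4-bis(benzyloxy)phenyl]propanoate; 3 3-aminopropan-1-ol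
Product: 4 3-[3,4-bis(benzyloxy)phenyl]-N-(3-hydroxypropyl)propanamide
Conditions: 3 (3 equiv), 1,5,7-triazabicyclo[4.4.0]dec-5-ene (10 mol%), toluene, 80 °C
Reagents that add atoms: none
Why: Base-catalysed ester aminolysis acylates the primary amine chemoselectively over the alcohol and gives the secondary amide with benzyl alcohol as the only co-product.

Step 3
Reactants: 4 3-[3,4-bis(benzyloxy)phenyl]-N-(3-hydroxypropyl)propanamide
Product: 5 2-{2-[3,4-bis(benzyloxy)phenyl]ethyl}-5,6-dihydro-4H-1,3-oxazine
Conditions: PPh3, diisopropyl azodicarboxylate, THF, 0 °C → rt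
Reagents that add atoms: none
Why: Mitsunobu cyclodehydration activates the primary hydroxyl, and the amide oxygen closes the six-membered cyclic imidate by intramolecular SN2 displacement (6-exo-tet).

Step 4
Reactants: 6 4-chlorobutan-1-ol
Product: 7 4-chlorobutyl trifluoromethanesulfonate
Conditions: (CF3SO2)2O, pyridine, CH2Cl2, −30 °C; cold aqueous wash, used at once
Reagents that add atoms: trifluoromethanesulfonic anhydride O=S(=O)(OS(=O)(=O)C(F)(F)F)C(F)(F)F
Why: O-sulfonylation (triflation) of a primary alcohol is fast at low temperature and leaves the remote chloride untouched, giving an electrophile whose two leaving groups differ greatly in reactivity.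

Step 5
Reactants: 5 2-{2-[3,4-bis(benzyloxy)phenyl]ethyl}-5,6-dihydro-4H-1,3-oxazine; 7 4-chlorobutyl trifluoromethanesulfonate
Product: 9 N-(3-azidopropyl)-3-[3,4-bis(benzyloxy)phenyl]-N-(4-chlorobutyl)propanamide, via N-(4-chlorobutyl)oxazinium triflate 8 (not isolated)
Conditions: 5 (1.05 equiv), MeCN, −20 °C → rt, 2 h; then NaN3 (1.5 equiv), 15-crown-5 (10 mol%), rt → 40 °C
Reagents that add atoms: sodium azide [Na+].[N-]=[N+]=[N-]
Why: Proposed new method: a stoichiometric one-unit version of cationic ring-opening of a cyclic imidate, in which the imidate nitrogen of 5 (its most nucleophilic site) is alkylated by the primary triflate 7 at low temperature, where this initiation is far faster than attack of a second oxazine on oxazinium 8 (propagation needs heat and is starved by the near 1:1 stoichiometry and the non-nucleophilic triflate counter-ion), and azide then attacks C6, the O–CH2 carbon of 8, in an SN2 step that expels the amide oxygen, so that the amide N–butyl bond, the tertiary amide and the C–N bond of the future primary amine arise regiospecifically in one flask without protecting groups while the alkyl chloride is too slow an electrophile to react with azide at 40 °C or below; the closest known reaction type is the initiation and azide end-capping of living cationic ring-opening polymerisation of 2-oxazolines and 2-oxazines (and nucleophilic opening of N-methyl-2-oxazolinium salts), which has not been shown as a three-component synthesis of N-acyl-N-alkyl-1,3-diamines from a side-chain-functionalised dihydrooxazine.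

Step 6
Reactants: 2 benzyl 3-[3,4-bis(benzyloxy)phenyl]propanoate; 10 N-benzylpropane-1,3-diamine
Product: 11 N-[3-(benzylamino)propyl]-3-[3,4-bis(benzyloxy)phenyl]propanamide
Conditions: 10 (1.5 equiv), 1,5,7-triazabicyclo[4.4.0]dec-5-ene (10 mol%), toluene, 80 °C
Reagents that add atoms: none
Why: Base-catalysed ester aminolysis occurs at the unhindered primary amine of 10 far faster than at its N-benzyl secondary amine, so the right-hand half is obtained with the future central nitrogen already carrying a hydrogenolysis-labile benzyl group.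

Step 7
Reactants: 9 N-(3-azidopropyl)-3-[3,4-bis(benzyloxy)phenyl]-N-(4-chlorobutyl)propanamide; 11 N-[3-(benzylamino)propyl]-3-[3,4-bis(benzyloxy)phenyl]propanamide
Product: 13 N-(3-azidopropyl)-N-{4-[benzyl(3-{3-[3,4-bis(benzyloxy)phenyl]propanamido}propyl)amino]butyl}-3-[3,4-bis(benzyloxy)phenyl]propanamide, via alkyl iodide 12 (not isolated)
Conditions: NaI (20 mol%), K2CO3 (2 equiv), MeCN, 70 °C
Reagents that add atoms: none
Why: Finkelstein halide exchange turns the primary chloride into the iodide in the flask, and the secondary amine displaces it by SN2 N-alkylation; the hindered tertiary benzylamine product resists quaternisation, and the azide, amides and benzyl ethers are inert.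

Step 8
Reactants: 13 N-(3-azidopropyl)-N-{4-[benzyl(3-{3-[3,4-bis(benzyloxy)phenyl]propanamido}propyl)amino]butyl}-3-[3,4-bis(benzyloxy)phenyl]propanamide
Product: 14 kukoamine B
Conditions: H2 (4 bar), Pd(OH)2/C, EtOH–AcOH (9:1), rt; basic ion-exchange work-up under argon
Reagents that add atoms: none
Why: Catalytic hydrogenolysis removes the four O-benzyl groups and the N-benzyl group as toluene and reduces the azide to the primary amine with loss of N2 in one operation, the acetic acid keeping the liberated amines protonated so that they neither poison the catalyst nor promote catechol oxidation or N-to-N acyl migration.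

## Compound list

1 | 3-(3,4-dihydroxyphenyl)propanoic acid (dihydrocaffeic acid) | OC(=O)CCc1ccc(O)c(O)c1 | starting material
2 | benzyl 3-[3,4-bis(benzyloxy)phenyl]propanoate | O=C(OCc1ccccc1)CCc1ccc(OCc2ccccc2)c(OCc2ccccc2)c1 | intermediate
3 | 3-aminopropan-1-ol | NCCCO | starting material
4 | 3-[3,4-bis(benzyloxy)phenyl]-N-(3-hydroxypropyl)propanamide | OCCCNC(=O)CCc1ccc(OCc2ccccc2)c(OCc2ccccc2)c1 | intermediate
5 | 2-{2-[3,4-bis(benzyloxy)phenyl]ethyl}-5,6-dihydro-4H-1,3-oxazine | C1CN=C(CCc2ccc(OCc3ccccc3)c(OCc3ccccc3)c2)OC1 | intermediate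
6 | 4-chlorobutan-1-ol | OCCCCCl | starting material
7 | 4-chlorobutyl trifluoromethanesulfonate | ClCCCCOS(=O)(=O)C(F)(F)F | intermediate
8 | 2-{2-[3,4-bis(benzyloxy)phenyl]ethyl}-3-(4-chlorobutyl)-5,6-dihydro-4H-1,3-oxazin-3-ium trifluoromethanesulfonate | ClCCCC[N+]1=C(CCc2ccc(OCc3ccccc3)c(OCc3ccccc3)c2)OCCC1.[O-]S(=O)(=O)C(F)(F)F | intermediate
9 | N-(3-azidopropyl)-3-[3,4-bis(benzyloxy)phenyl]-N-(4-chlorobutyl)propanamide | [N-]=[N+]=NCCCN(CCCCCl)C(=O)CCc1ccc(OCc2ccccc2)c(OCc2ccccc2)c1 | intermediate
10 | N-benzylpropane-1,3-diamine | NCCCNCc1ccccc1 | starting material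
11 | N-[3-(benzylamino)propyl]-3-[3,4-bis(benzyloxy)phenyl]propanamide | O=C(CCc1ccc(OCc2ccccc2)c(OCc2ccccc2)c1)NCCCNCc1ccccc1 | intermediate
12 | N-(3-azidopropyl)-3-[3,4-bis(benzyloxy)phenyl]-N-(4-iodobutyl)propanamide | [N-]=[N+]=NCCCN(CCCCI)C(=O)CCc1ccc(OCc2ccccc2)c(OCc2ccccc2)c1 | intermediate
13 | N-(3-azidopropyl)-N-{4-[benzyl(3-{3-[3,4-bis(benzyloxy)phenyl]propanamido}propyl)amino]butyl}-3-[3,4-bis(benzyloxy)phenyl]propanamide | [N-]=[N+]=NCCCN(CCCCN(Cc1ccccc1)CCCNC(=O)CCc1ccc(OCc2ccccc2)c(OCc2ccccc2)c1)C(=O)CCc1ccc(OCc2ccccc2)c(OCc2ccccc2)c1 | intermediate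
14 | kukoamine B, N-(3-aminopropyl)-3-(3,4-dihydroxyphenyl)-N-{4-[(3-{[3-(3,4-dihydroxyphenyl)propanoyl]amino}propyl)amino]butyl}propanamide | NCCCN(CCCCNCCCNC(=O)CCc1ccc(O)c(O)c1)C(=O)CCc1ccc(O)c(O)c1 | target

## Step count and risks

Total step count: 8.
Longest linear sequence: 6 steps (steps 1, 2, 3, 5, 7, 8). Steps 4 and 6 are side branches.

Three steps most likely to fail:

**Step 5 (the proposed new step).** Risks are oligomerisation (a second molecule of 5 opening oxazinium 8), hydrolytic opening of 8 at C2 on work-up if azide capture is slow, and decomposition of triflate 7. The fallback uses known chemistry only; it sets out from 2 and comes back to the route at 9. Ester 2 is subjected to aminolysis with commercial 3-azidopropan-1-amine under the conditions of step 2 to give N-(3-azidopropyl)-3-[3,4-bis(benzyloxy)phenyl]propanamide F1. Its sodium amidate (NaH, DMF, 0 °C) is then N-alkylated with 1-bromo-4-chlorobutane, the bromide being displaced selectively, to give 9. This is the classical N-alkylation of a secondary amide; it avoids the oxazine altogether, at the cost of strong base and some O-alkylation and elimination.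

**Step 7.** Risks are sluggish SN2 attack by the hindered secondary N-benzyl amine, elimination, or partial quaternisation. The fallback sets out from 9 (with 4 as the second component) and comes back at 13, and makes the tertiary amine by reductive amination instead of alkylation. Compound 9 is heated with excess benzylamine (K2CO3, NaI cat., MeCN, 60 °C) to give N-(3-azidopropyl)-N-[4-(benzylamino)butyl]-3-[3,4-bis(benzyloxy)phenyl]propanamide F2. Alcohol 4 is oxidised with Dess–Martin periodinane (CH2Cl2, 0 °C) to 3-[3,4-bis(benzyloxy)phenyl]-N-(3-oxopropyl)propanamide F3, used at once. Reductive amination of F3 with F2 (NaBH(OAc)3, 1,2-dichloroethane, rt) gives 13.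

**Step 8.** Risks are incomplete hydrogenolysis of the tertiary N-benzyl group, catalyst poisoning by the polyamine, and catechol oxidation during a prolonged reaction. The fallback sets out from 13 and comes back at 14, and removes the N-benzyl group chemically before a milder hydrogenation. Compound 13 is treated with 1-chloroethyl chloroformate (1,2-dichloroethane, reflux), which cleaves the benzyl group as benzyl chloride and gives 1-chloroethyl N-(4-{N-(3-azidopropyl)-3-[3,4-bis(benzyloxy)phenyl]propanamido}butyl)-N-(3-{3-[3,4-bis(benzyloxy)phenyl]propanamido}propyl)carbamate F4. Methanolysis (MeOH, reflux) gives the secondary amine N-(3-azidopropyl)-3-[3,4-bis(benzyloxy)phenyl]-N-{4-[(3-{3-[3,4-bis(benzyloxy)phenyl]propanamido}propyl)amino]butyl}propanamide F5. F5 then needs only O-debenzylation and azide reduction (H2 1 bar, Pd/C, EtOH–AcOH, rt) to give 14.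

## Further compounds

F1 | step 5 | N-(3-azidopropyl)-3-[3,4-bis(benzyloxy)phenyl]propanamide | [N-]=[N+]=NCCCNC(=O)CCc1ccc(OCc2ccccc2)c(OCc2ccccc2)c1
F2 | step 7 | N-(3-azidopropyl)-N-[4-(benzylamino)butyl]-3-[3,4-bis(benzyloxy)phenyl]propanamide | [N-]=[N+]=NCCCN(CCCCNCc1ccccc1)C(=O)CCc1ccc(OCc2ccccc2)c(OCc2ccccc2)c1
F3 | step 7 | 3-[3,4-bis(benzyloxy)phenyl]-N-(3-oxopropyl)propanamide | O=CCCNC(=O)CCc1ccc(OCc2ccccc2)c(OCc2ccccc2)c1
F4 | step 8 | 1-chloroethyl N-(4-{N-(3-azidopropyl)-3-[3,4-bis(benzyloxy)phenyl]propanamido}butyl)-N-(3-{3-[3,4-bis(benzyloxy)phenyl]propanamido}propyl)carbamate | CC(Cl)OC(=O)N(CCCCN(CCCN=[N+]=[N-])C(=O)CCc1ccc(OCc2ccccc2)c(OCc2ccccc2)c1)CCCNC(=O)CCc1ccc(OCc2ccccc2)c(OCc2ccccc2)c1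
F5 | step 8 | N-(3-azidopropyl)-3-[3,4-bis(benzyloxy)phenyl]-N-{4-[(3-{3-[3,4-bis(benzyloxy)phenyl]propanamido}propyl)amino]butyl}propanamide | [N-]=[N+]=NCCCN(CCCCNCCCNC(=O)CCc1ccc(OCc2ccccc2)c(OCc2ccccc2)c1)C(=O)CCc1ccc(OCc2ccccc2)c(OCc2ccccc2)c1
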